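**Plan**

1. Numbering: phthalide numbering, unprimed for the butylidene half (ring A, C1–C11), primed for the other half (ring B, C1'–C11'). The cyclopentane is C6–C7–C7a'–C3a'–C3'. β is the face of the central ring that carries C1'.
2. Retrosynthesis: the enabling feature is the α-acyloxy ketone C3'(O2')–C8'(=O) on the cyclopentane. Cutting C3'–C6 and putting the butanoyl carbon C8' back between C3' and C6 (acyloin-type retron) gives a cyclohexane C3'–C8'–C6–C7–C7a'–C3a' with a leaving group on C3' and OH on C8'.
3. That cyclohexane is cut at C6–C8' and C7–C7a' ([4+2]) into a 5-hydroxy-2-pyranone carrying ring B and the ring-opened keto ester of (Z)-ligustilide; both pieces come from (Z)-ligustilide.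
4. Forward: ligustilide → keto ester → hydroxypyranone; cycloaddition builds the central six-membered ring as a lactone-bridged bicyclo[2.2.2]octane; hydrolysis frees a tricyclic chair; ring A is closed again to the butylidene lactone and half B to a bridged acetoxy lactone; ring contraction gives the cyclopentane inside the final oxabicyclo[2.2.1]heptanone.
5. Stereochemistry: C8', C7a' and C6 from the chiral-base-controlled cycloaddition; C7 and C3a' by equilibration in the tricyclic chair (trans-anti-trans); C3' by the stereospecific shift (retention at C6, inversion at C3'); the Z alkene is the thermodynamic enol lactone.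

Key step: step 6

Remark on the chemistry: as written, H-6 and H-7 are trans, so ring A is trans-fused to the oxabicyclo[2.2.1]heptanone; this strained fusion is therefore fixed in a strain-free precursor and the bicycle is closed last by an irreversible shift.

**Route**

Step 1
Reactants: 1 (Z)-ligustilide
Product: 2 methyl 2-pentanoylcyclohexa-1,5-diene-1-carboxylate
Conditions: K2CO3 (0.1 equiv), MeOH, 0 °C, argon
Reagents that add atoms: methanol (CO)
Why: Base-catalysed methanolysis (transesterification) of the enol lactone is driven by ketonisation of the released enol; it unmasks the C3 ketone, which makes C6 the δ-carbon of a dienone and C7–H vinylogously acidic, and it creates no stereocenter.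

Step 2
Reactants: 2 methyl 2-pentanoylcyclohexa-1,5-diene-1-carboxylate
Product: 4 4-hydroxy-3-propyl-5,6-dihydro-1H-isochromen-1-one, via α-hydroxy keto ester 3 (not isolated)
Conditions: KN(SiMe3)2 (1.1 equiv), THF, −78 °C (2 added slowly to the base); 2-(phenylsulfonyl)-3-phenyloxaziridine (1.2 equiv), −78 → 0 °C; AcOH
Reagents that add atoms: 2-(phenylsulfonyl)-3-phenyloxaziridine (O=S(=O)(c1ccccc1)N1OC1c1ccccc1)
Why: The potassium enolate forms at the only ketone α-CH2 (C8) and is hydroxylated by the N-sulfonyloxaziridine (enolate α-hydroxylation), after which the C8 alkoxide lactonises onto the neighbouring methyl ester (6-exo-trig) and the isochromane-1,4-dione enolises to the 5-hydroxy-2-pyranone, so no stereocenter remains.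

Step 3
Reactants: 4 4-hydroxy-3-propyl-5,6-dihydro-1H-isochromen-1-one, 2 methyl 2-pentanoylcyclohexa-1,5-diene-1-carboxylate (1.5 equiv)
Product: 5 endo bicyclo[2.2.2] keto lactone (lactone bridge C8'–O–C1'; C3' ketone; ring A as keto ester cis-fused at C6–C7)
Conditions: O-benzylcupreidine or O-benzylcupreine (9-benzyl ether of 6'-demethylquinidine or 6'-demethylquinine, C26H28N2O2, 10 mol %; whichever series gives 5 as drawn), toluene, −20 → 0 °C, argon
Reagents that add atoms: none
Why: Proposed new method: the amine deprotonates the vinylogous acid 4 to a chiral 5-oxido-2-pyranone ion pair whose C8' (carbon 6 of the pyranone, the enolate carbon) adds to the δ-carbon C6 of dienone 2 while C7 closes onto C7a' (β-carbon of the C3' enone) in an asynchronous, anion-accelerated [4+2] (Michael–Michael) cycloaddition in which no intermediate should accumulate; the closest known reaction type is the amine-catalysed Diels–Alder reaction of 3-hydroxy-2-pyranones with enones, which cinchona bases render enantioselective; the ion pair is expected to fix the face of the pyranone (C8', C7a', sense to be established on the first run), the endo orientation of ring A under the oxido-diene fixes C6, the ring closure makes C7 cis to C6, and C3a' is set by protonation under the equilibrating amine with H-3a' on the side of the C6–C7 bridge; 2 is not deprotonated by the weak base, which secures cross-coupling over self-coupling.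

Step 4
Reactants: 5 endo bicyclo[2.2.2] keto lactone
Product: 7 trans-anti-trans hydroxy keto diacid, via cis-fused hydroxy keto acid 6 (not isolated)
Conditions: LiOH (6 equiv), THF/H2O 3:1, degassed, 0 → 23 °C; then 1 M HCl to pH 3 at 0 °C
Reagents that add atoms: lithium hydroxide ([Li+].[OH-]); water (O)
Why: Saponification opens the strained α-acyloxy lactone bridge and the keto ester, and in the released cyclohexanone chair C7 (γ to the C3 ketone through C7a=C3a) and C3a' (α to the C3' ketone) equilibrate by enolisation to the trans-anti-trans isomer, the only one without a 1,3-diaxial contact to the axial propyl group; as carboxylates the acid groups cannot trap a shifted ketol as a lactone.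

Step 5
Reactants: 7 trans-anti-trans hydroxy keto diacid
Product: 8 bridged acetoxy lactone carrying the (Z)-butylidene butenolide (C3'-OAc; lactone C1'–O2'–C3'; free C8'-OH)
Conditions: Ac2O, NaOAc (2 equiv), 70 °C, no acylation catalyst
Reagents that add atoms: acetic anhydride (CC(=O)OC(C)=O)
Why: Acetic anhydride cyclodehydrates the γ-keto acid of half A to the thermodynamically favoured (Z)-enol lactone, which removes the acidity of C7–H and locks the trans fusion, while on half B the axial C1' carboxyl adds to the C3' ketone and the lactol is acetylated to a pseudo-ester (acetoxy lactone) that cannot eliminate because either enol lactone would be a bridgehead alkene; the lactone bridge sets C3' with O2' axial (cis to C1') and OAc equatorial, and the hindered tertiary C8' hydroxyl should stay free.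

Step 6
Reactants: 8 bridged acetoxy lactone carrying the (Z)-butylidene butenolide
Product: 9 CNP0423313.2 (target)
Conditions: Me3SiOSO2CF3 (0.2 equiv), 4 Å molecular sieves, CH2Cl2, −78 → −20 °C; pyridine quench
Reagents that add atoms: none
Why: Proposed new method: Me3SiOSO2CF3 ionises the equatorial acylal acetate on C3' while the antiperiplanar ring bond C8'–C6 migrates to C3' and the C8' hydroxyl collapses to the butanoyl ketone, so the cyclohexane C3'–C8'–C6–C7–C7a'–C3a' contracts to the cyclopentane and the 6-oxabicyclo[3.2.1]octanone becomes the 2-oxabicyclo[2.2.1]heptanone. The closest known reaction types are the semipinacol (acyloin-type, Tiffeneau–Demjanov-like) ring contraction of 2-hydroxycyclohexyl derivatives with an equatorial leaving group and the Lewis acid ionisation of anomeric acetates. The five-membered carbocycle is closed by the suprafacial 1,2-shift itself through a three-centre transition state, with no separate cyclisation event, and the γ-lactone ring is carried through unchanged. The new quaternary stereocenter C3' is set by inversion (C6 enters anti to the leaving acetate) with O2' held on the face of C1' by the lactone tether, and C6 migrates with retention, so the trans relation of H-6 and H-7 fixed in 7 is transferred unchanged. The step needs migration of the ring bond in preference to propyl, H-3a' or C7a': only C8'–C6 is both antiperiplanar to C3'–OAc in the chair locked by the diaxial lactone bridge and pushed by the hydroxyl on C8', whereas the axial propyl is gauche to the leaving group. Loss of acetic acid makes the shift irreversible, so the strained trans-fused bicycle cannot return to a six-membered ketol.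

**Compound list**

1 | (Z)-ligustilide, (3Z)-3-butylidene-4,5-dihydro-2-benzofuran-1(3H)-one | CCC/C=C1\OC(=O)C2=C1CCC=C2 | starting material
2 | methyl 2-pentanoylcyclohexa-1,5-diene-1-carboxylate (ring-opened keto ester of 1) | CCCCC(=O)C1=C(C(=O)OC)C=CCC1 | intermediate
3 | methyl 2-(2-hydroxypentanoyl)cyclohexa-1,5-diene-1-carboxylate (racemic, present as potassium alkoxide) | CCCC(O)C(=O)C1=C(C(=O)OC)C=CCC1 | intermediate (not isolated)
4 | 4-hydroxy-3-propyl-5,6-dihydro-1H-isochromen-1-one (5-hydroxy-2-pyranone fused to ring B; enol form of the isochromane-1,4-dione) | CCCC1=C(O)C2=C(C=CCC2)C(=O)O1 | intermediate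
5 | bicyclo[2.2.2] keto lactone: lactone bridge from O on C8' to C1' on C7a' (β), propyl on C8' α, C3' ketone, H-3a' α (side of the C6–C7 bridge), ring B cyclohexene C6'=C7', ring A (methyl 2-pentanoylcyclohex-1-ene-1-carboxylate unit) cis-fused at C6–C7 with C5 and C7a both α (endo) | CCCCC(=O)C1=C(C(=O)OC)[C@@H]2[C@H](CC1)[C@]4(CCC)C(=O)[C@H]3CCC=C[C@]23C(=O)O4 | intermediate
6 | cis-fused hydroxy keto acid: lactone bridge of 5 hydrolysed (CO2H on C7a', tertiary OH on C8'), half A still methyl keto ester, C7 not yet epimerised | CCCCC(=O)C1=C(C(=O)OC)[C@@H]2[C@H](CC1)[C@](O)(CCC)C(=O)[C@H]3CCC=C[C@]23C(O)=O | intermediate (not isolated)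
7 | trans-anti-trans tricyclic hydroxy keto diacid: central cyclohexanone chair with CO2H axial on C7a' (β), C3' ketone, C8' with OH β (equatorial) and propyl α (axial); ring B trans-fused (H-3a' α); ring A trans-fused (H-6 β, H-7 α) with CO2H on C7a and pentanoyl on C3a | CCCCC(=O)C1=C(C(O)=O)[C@H]2[C@H](CC1)[C@](O)(CCC)C(=O)[C@H]3CCC=C[C@]23C(O)=O | intermediate
8 | bridged acetoxy lactone: half A closed to the (Z)-butylidene butenolide; on half B a γ-lactone from C1' to O2' on C3' (axial, β) bridges the central chair (6-oxabicyclo[3.2.1]octan-7-one), OAc on C3' equatorial (α), C8' with OH β and propyl α; H-6 β, H-7 α, H-3a' α | CCC/C=C1\OC(=O)C2=C1CC[C@H]3[C@H]2[C@@]24C=CCC[C@@H]2[C@](OC(C)=O)(OC4=O)[C@@]3(O)CCC | intermediate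
9 | CNP0423313.2 | CCC/C=C1\OC(=O)C2=C1CC[C@H]1[C@H]2[C@@]23C=CCC[C@@H]2[C@]1(C(=O)CCC)OC3=O | target

**Count and risks**

Total steps: 6. Longest linear sequence: 6 steps (1 → 2 → 4 → 5 → 7 → 8 → 9); compound 2 enters twice (steps 2 and 3).

Steps most likely to fail:

- Step 6 (key step, proposed new method). Ionisation at the bridgehead acylal may be too slow, or may end in return of acetate or capture of the cation without migration, and silyl capping of the C8' hydroxyl may take away the push. The fallback sets out from 8 and returns at 9. The acylal of 8 is hydrolysed (NaHCO3, THF/H2O, 23 °C) to the free hydroxy keto acid F1. With NaH (2.2 equiv) in THF the dianion of F1 undergoes the base-mediated α-ketol (acyloin) rearrangement, which equilibrates the six-membered ketol with the ring-contracted hydroxy acid F2. 2,4,6-Trichlorobenzoyl chloride is then added to the equilibrating mixture (Yamaguchi mixed anhydride); only the tertiary alkoxide of F2, which sits cis to the carboxyl, can be acylated, and this pulls the ring contraction through to 9.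

- Step 3 (proposed new method). Carbon–carbon bond formation at the fully substituted C8' may be outrun by reversible O-alkylation or by self-condensation of 4, the ring closure may take the exo orientation, and facial control by the chiral base may be poor.

- Step 4. While the ketol is free in hydroxide the propyl group may shift (acyloin shift within the six-membered ring), the central ring may open by retro-Michael cleavage, or the epimerisation at C7 may stay incomplete. The fallback sets out from 5 and returns at 7. HCl in MeOH adds methanol to the C3' ketone and moves the lactone from the oxygen on C8' to the new oxygen on C3', which gives the cis-fused bridged methoxy lactone F3 with the ketone masked. 1,8-Diazabicyclo[5.4.0]undec-7-ene (DBU) in toluene then epimerises C7 alone to the trans-fused methoxy lactone F4. Brief treatment with LiOH in THF/H2O at 0 °C and acidification open the acylal and the ester of half A and give 7.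

**Further compounds**

F1 | step 6 | free hydroxy keto acid (8 with the acylal hydrolysed: C3' ketone, CO2H on C7a', OH on C8', butenolide intact) | CCC/C=C1\OC(=O)C2=C1CC[C@H]3[C@H]2[C@@]2(C(O)=O)C=CCC[C@@H]2C(=O)[C@@]3(O)CCC
F2 | step 6 | ring-contracted hydroxy acid (9 with the bridged lactone open: tertiary OH and butanoyl on C3', CO2H on C7a') | CCC/C=C1\OC(=O)C2=C1CC[C@H]1[C@H]2[C@@]2(C(O)=O)C=CCC[C@@H]2[C@@]1(O)C(=O)CCC
F3 | step 4 | cis-fused bridged methoxy lactone (C3' with OMe and lactone oxygen, free OH on C8', half A as methyl keto ester) | CCCCC(=O)C1=C(C(=O)OC)[C@@H]2[C@H](CC1)[C@](O)(CCC)[C@]4(OC)[C@H]3CCC=C[C@]23C(=O)O4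
F4 | step 4 | trans-fused bridged methoxy lactone (C7 epimer of F3) | CCCCC(=O)C1=C(C(=O)OC)[C@H]2[C@H](CC1)[C@](O)(CCC)[C@]4(OC)[C@H]3CCC=C[C@]23C(=O)O4
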